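**Plan**
1. Retrosynthesis: the ten O-benzyl groups and a bromine cap on C8 of the upper unit go last. One operation then cuts the C4–C8' interflavan bond and the O1–C8a aryl ether bond of the upper pyran ring.
2. This leaves the catechin ester 15 and an open chain, C2(OSiMe3)–C3(OBn)–C4(OSiMe3), between ring B and a 2-fluoroaryl ring A. The chain is cut at C4–C4a (aryllithium + Weinreb amide) and at C2–C3 (glycolate aldol).
3. Forward: ring A (from 5-fluororesorcinol) is joined to the aldol piece, the ketone is reduced and the diol silylated. The upper pyran ring then closes by O1–C8a and the two flavan units are joined in the same pot; hydrogenolysis ends the route. The lower unit is (+)-catechin with its rings intact.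
4. Stereochemistry: lower C2/C3 come from (+)-catechin. Upper C2/C3 come from an Evans syn-glycolate aldol and are kept because the C2–O bond is never broken (this gives the 2,3-cis ring). Upper C4 comes from β-face attack of C8' on the ring-bound C4 cation (3,4-trans).
5. Enabling feature: in ring A, C8a is ortho to the benzylic carbon C4 and meta to the oxygens on C5 and C7. A C4 cation stabilised by those oxygens puts ortho positive charge on C8a, so a fluorine there is displaced by the C2 oxygen, and the displacement returns the C4 cation inside the new pyran ring.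

Key step: step 10

Remark: flavan numbering (C2, C3, C4, C4a–C8a; primes for the lower unit) is used for the open-chain compounds too. C4 of 10, 11 and 16 is a mixture of epimers, which is immaterial because C4 is ionised in step 10. Compounds 1, 4, 5, 12 and 14 are taken as commercial.

**Step 1**
Reactants: 1 5-fluorobenzene-1,3-diol
Product: 2 1,3-bis(benzyloxy)-5-fluorobenzene
Conditions: BnBr (2.2 equiv), K2CO3, DMF, rt
Reagents that add atoms: benzyl bromide, BrCc1ccccc1
Why: Williamson O-alkylation of both phenols (SN2); no stereocentre.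

**Step 2**
Reactants: 2 1,3-bis(benzyloxy)-5-fluorobenzene
Product: 3 1,5-bis(benzyloxy)-2,4-dibromo-3-fluorobenzene
Conditions: NBS (2.05 equiv), MeCN, 0 °C to rt
Reagents that add atoms: N-bromosuccinimide, O=C1CCC(=O)N1Br
Why: Electrophilic aromatic bromination; each position next to fluorine is ortho to one and para to the other benzyloxy group, while the position between the two benzyloxy groups is the hindered one (the pattern of 2,6-dihalogenation of 3,5-dialkoxyaryl rings); one bromine serves for lithiation, the other becomes the C8 cap.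

**Step 3**
Reactants: 4 (S)-4-benzyl-3-[(benzyloxy)acetyl]oxazolidin-2-one; 5 3,4-bis(benzyloxy)benzaldehyde
Product: 6 (S)-4-benzyl-3-{(2S,3R)-2-(benzyloxy)-3-[3,4-bis(benzyloxy)phenyl]-3-hydroxypropanoyl}oxazolidin-2-one
Conditions: Bu2BOTf, Et3N, CH2Cl2, −78 to 0 °C; then 5, −78 to 0 °C; pH 7 buffer, MeOH, H2O2
Reagents that add atoms: none
Why: Evans syn-glycolate aldol through the (Z)-boron enolate and a Zimmerman–Traxler chair; the (S)-benzyl auxiliary sets both new centres (2S,3R), the syn pair that becomes C3/C2 of the upper unit.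

**Step 4**
Reactants: 6 Evans aldol adduct
Product: 7 (2S,3R)-2-(benzyloxy)-3-[3,4-bis(benzyloxy)phenyl]-3-hydroxy-N-methoxy-N-methylpropanamide
Conditions: MeONHMe·HCl, AlMe3, THF/CH2Cl2, −20 to 0 °C; Rochelle salt work-up
Reagents that add atoms: N,O-dimethylhydroxylamine hydrochloride, CNOC.Cl
Why: Aluminium-amide transamidation of the N-acyloxazolidinone (Weinreb amide formation), assisted by the free β-hydroxyl; no stereocentre is touched.

**Step 5**
Reactants: 7 Weinreb amide; 3 1,5-bis(benzyloxy)-2,4-dibromo-3-fluorobenzene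
Product: 9 (2S,3R)-2-(benzyloxy)-3-[3,4-bis(benzyloxy)phenyl]-1-[4,6-bis(benzyloxy)-3-bromo-2-fluorophenyl]-3-hydroxypropan-1-one, via aryllithium 8 (not isolated)
Conditions: 3 (2.4 equiv), n-BuLi (2.3 equiv), THF, −78 °C; then 7, −78 to −60 °C; aq NH4Cl at −78 °C
Reagents that add atoms: none
Why: Bromine–lithium exchange of one of two equivalent bromines, then acyl substitution on the Weinreb amide, whose chelated tetrahedral intermediate stops over-addition; −78 °C keeps the o-fluoroaryllithium from losing LiF, and the first equivalent of 8 acts as base for the hydroxyl.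

**Step 6**
Reactants: 9 β-hydroxy ketone
Product: 10 (1RS,2S,3R)-2-(benzyloxy)-3-[3,4-bis(benzyloxy)phenyl]-1-[4,6-bis(benzyloxy)-3-bromo-2-fluorophenyl]propane-1,3-diol (C1 bears the bromofluoroaryl ring)
Conditions: NaBH4, CeCl3·7H2O, MeOH/THF, −40 °C
Reagents that add atoms: none
Why: Luche-type borohydride reduction of the aryl ketone under non-basic conditions, so that the β-hydroxyl does not cyclise onto the o-fluoroaryl ketone; the new C4 centre needs no control.

**Step 7**
Reactants: 10 diol
Product: 11 (1RS,2S,3R)-2-(benzyloxy)-3-[3,4-bis(benzyloxy)phenyl]-1-[4,6-bis(benzyloxy)-3-bromo-2-fluorophenyl]-1,3-bis(trimethylsilyloxy)propane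
Conditions: TMSCl (2.5 equiv), imidazole, CH2Cl2, 0 °C; non-aqueous work-up (hexane, filtration)
Reagents that add atoms: chlorotrimethylsilane, C[Si](C)(C)Cl
Why: Silylation of both secondary alcohols; it supplies the C4 leaving group and the silyl oxygen nucleophile at C2, so that step 10 is driven by Si–F bond formation and sets no HF free.

**Step 8**
Reactants: 12 (+)-catechin
Product: 13 5,7,3',4'-tetra-O-benzyl-(+)-catechin
Conditions: BnBr (4.4 equiv), K2CO3, DMF, −10 °C to rt
Reagents that add atoms: benzyl bromide, BrCc1ccccc1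
Why: Williamson benzylation of the four phenols; the aliphatic 3-OH is not alkylated under carbonate conditions and both stereocentres are untouched.

**Step 9**
Reactants: 13 tetra-O-benzylcatechin; 14 4-(benzyloxy)benzoic acid
Product: 15 (2R,3S)-5,7-bis(benzyloxy)-2-[3,4-bis(benzyloxy)phenyl]chroman-3-yl 4-(benzyloxy)benzoate
Conditions: DCC, DMAP, CH2Cl2, rt
Reagents that add atoms: none
Why: Steglich esterification of the secondary 3-OH; the acyl group is placed on the lower unit before the units are joined, so the two 3-oxygens never have to be told apart.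

**Step 10**
Reactants: 11 bis-silyl ether; 15 catechin ester
Product: 17 benzylated 8-bromo dimer, via 4-silyloxyflavan 16 (not isolated)
Conditions: (i) TMSOTf (0.2 equiv), CH2Cl2 (0.01 M), −78 to −30 °C until 11 is consumed; (ii) −78 °C, 15 (1.5 equiv), TMSOTf (0.5 equiv); Et3N, then aq NaHCO3
Reagents that add atoms: none
Why: Proposed new method: TMSOTf ionises the C4–OSiMe3 bond of 11 (the cation is stabilised by the ortho C5 and para C7 benzyloxy groups and places positive charge on C8a), the C2 silyl ether oxygen adds ipso to fluorine at C8a, and fluoride leaves as Me3SiF, which re-aromatises ring A and returns the C4 cation inside the pyran ring; this cation is held as silyl ether 16 until 15 is added and then alkylates C8 of 15 (Friedel–Crafts). Closest known reaction types: carbenium-ion-activated SNAr in xanthylium and triarylcarbenium dyes, carbonyl-activated SNAr of β-alkoxides on o-fluoroaryl ketones (chroman-4-ones), and Si–F-driven coupling of silyl ethers with α-fluoro ethers (glycosyl fluorides) under TMSOTf; their combination on a transient secondary benzylic cation is new. The pyran ring closes by a six-membered ipso addition–elimination at C8a (6-exo-trig with respect to the C8a=C8 bond), with the side chain held syn to the small fluorine and not to the C5 benzyloxy group. C2 and C3 keep the aldol configuration because no bond to either is broken (the syn pair becomes the 2,3-cis ring), and the new C4 centre is set by attack of 15 on the half-chair cation from the β face, anti to the cis 2-aryl and 3-benzyloxy groups (3,4-trans). Required selectivities are ionisation at C4 and not C2 (o,p-dialkoxybenzyl versus p-alkoxybenzyl cation), closure at C8a and not C5 (only fluoride leaves irreversibly), closure before any π-nucleophile meets the open-chain cation (15 is added afterwards), no self-alkylation (the C8 bromine blocks and deactivates ring A) and C8 over C6 attack on 15 (the usual preference of 5,7-di-O-benzyl flavan-3-ols).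

**Step 11**
Reactants: 17 protected dimer
Product: 18 target (ester on the catechin unit; upper 2R,3R,4R; lower 2R,3S)
Conditions: H2 (1 atm), Pd(OH)2/C, Et3N (1.2 equiv), THF/MeOH/H2O, rt
Reagents that add atoms: none
Why: Hydrogenolysis of ten benzyl ethers together with hydrodebromination of the C8 cap, the standard end-game for benzylated, bromine-capped proanthocyanidins; the aryl ester, the pyran rings and the interflavan bond are not cleaved and no stereocentre is affected.

**Compound list**
1 | 5-fluorobenzene-1,3-diol | Oc1cc(O)cc(F)c1 | starting material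
2 | 1,3-bis(benzyloxy)-5-fluorobenzene | Fc1cc(OCc2ccccc2)cc(OCc2ccccc2)c1 | intermediate
3 | 1,5-bis(benzyloxy)-2,4-dibromo-3-fluorobenzene | Fc1c(Br)c(OCc2ccccc2)cc(OCc2ccccc2)c1Br | intermediate
4 | (S)-4-benzyl-3-[(benzyloxy)acetyl]oxazolidin-2-one | O=C(COCc1ccccc1)N1[C@@H](Cc2ccccc2)COC1=O | starting material
5 | 3,4-bis(benzyloxy)benzaldehyde | O=Cc1ccc(OCc2ccccc2)c(OCc2ccccc2)c1 | starting material
6 | (S)-4-benzyl-3-{(2S,3R)-2-(benzyloxy)-3-[3,4-bis(benzyloxy)phenyl]-3-hydroxypropanoyl}oxazolidin-2-one | O[C@H](c1ccc(OCc2ccccc2)c(OCc2ccccc2)c1)[C@H](OCc1ccccc1)C(=O)N1[C@@H](Cc2ccccc2)COC1=O | intermediate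
7 | (2S,3R)-2-(benzyloxy)-3-[3,4-bis(benzyloxy)phenyl]-3-hydroxy-N-methoxy-N-methylpropanamide | O[C@H](c1ccc(OCc2ccccc2)c(OCc2ccccc2)c1)[C@H](OCc1ccccc1)C(=O)N(C)OC | intermediate
8 | [4,6-bis(benzyloxy)-3-bromo-2-fluorophenyl]lithium | [Li]c1c(F)c(Br)c(OCc2ccccc2)cc1OCc1ccccc1 | intermediate (not isolated)
9 | (2S,3R)-2-(benzyloxy)-3-[3,4-bis(benzyloxy)phenyl]-1-[4,6-bis(benzyloxy)-3-bromo-2-fluorophenyl]-3-hydroxypropan-1-one | O[C@H](c1ccc(OCc2ccccc2)c(OCc2ccccc2)c1)[C@H](OCc1ccccc1)C(=O)c1c(F)c(Br)c(OCc2ccccc2)cc1OCc1ccccc1 | intermediate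
10 | (1RS,2S,3R)-2-(benzyloxy)-3-[3,4-bis(benzyloxy)phenyl]-1-[4,6-bis(benzyloxy)-3-bromo-2-fluorophenyl]propane-1,3-diol | O[C@H](c1ccc(OCc2ccccc2)c(OCc2ccccc2)c1)[C@H](OCc1ccccc1)C(O)c1c(F)c(Br)c(OCc2ccccc2)cc1OCc1ccccc1 | intermediate
11 | 1,3-bis(trimethylsilyl) ether of 10 | C[Si](C)(C)O[C@H](c1ccc(OCc2ccccc2)c(OCc2ccccc2)c1)[C@H](OCc1ccccc1)C(O[Si](C)(C)C)c1c(F)c(Br)c(OCc2ccccc2)cc1OCc1ccccc1 | intermediate
12 | (+)-catechin, (2R,3S) | O[C@H]1Cc2c(O)cc(O)cc2O[C@@H]1c1ccc(O)c(O)c1 | starting material
13 | 5,7,3',4'-tetra-O-benzyl-(+)-catechin | O[C@H]1Cc2c(OCc3ccccc3)cc(OCc3ccccc3)cc2O[C@@H]1c1ccc(OCc2ccccc2)c(OCc2ccccc2)c1 | intermediate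
14 | 4-(benzyloxy)benzoic acid | OC(=O)c1ccc(OCc2ccccc2)cc1 | starting material
15 | (2R,3S)-5,7-bis(benzyloxy)-2-[3,4-bis(benzyloxy)phenyl]chroman-3-yl 4-(benzyloxy)benzoate | O=C(O[C@H]1Cc2c(OCc3ccccc3)cc(OCc3ccccc3)cc2O[C@@H]1c1ccc(OCc2ccccc2)c(OCc2ccccc2)c1)c1ccc(OCc2ccccc2)cc1 | intermediate
16 | (2R,3S,4RS)-3,5,7-tris(benzyloxy)-2-[3,4-bis(benzyloxy)phenyl]-8-bromo-4-(trimethylsilyloxy)chromane (2,3-cis) | C[Si](C)(C)OC1c2c(OCc3ccccc3)cc(OCc3ccccc3)c(Br)c2O[C@H](c2ccc(OCc3ccccc3)c(OCc3ccccc3)c2)[C@@H]1OCc1ccccc1 | intermediate (not isolated)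
17 | benzylated 8-bromo dimer | O=C(O[C@H]1Cc2c(OCc3ccccc3)cc(OCc3ccccc3)c([C@H]3c4c(OCc5ccccc5)cc(OCc5ccccc5)c(Br)c4O[C@H](c4ccc(OCc5ccccc5)c(OCc5ccccc5)c4)[C@@H]3OCc3ccccc3)c2O[C@@H]1c1ccc(OCc2ccccc2)c(OCc2ccccc2)c1)c1ccc(OCc2ccccc2)cc1 | intermediate
18 | target | O=C(O[C@H]1Cc2c(O)cc(O)c([C@H]3c4c(O)cc(O)cc4O[C@H](c4ccc(O)c(O)c4)[C@@H]3O)c2O[C@@H]1c1ccc(O)c(O)c1)c1ccc(O)cc1 | target

**Totals**
Total step count: 11. Longest linear sequence: 7 steps (3, 4, 5, 6, 7, 10, 11; the ring-A branch 1, 2, 5, 6, 7, 10, 11 is equally long).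

**Steps most likely to fail**

Step 10 (proposed new method). The open-chain C4 cation may be consumed before the C2 oxygen reaches C8a, by loss of H3 to an enol ether, by 1,2-hydride shift or by five-membered Friedel–Crafts closure through ring B. Closure may also go to C5 with loss of the benzyloxy group, or C2 may ionise and lose its configuration. The fallback uses known chemistry, sets out from 10 and comes back at 17. KH with 18-crown-6 in THF/DMF (0 °C to rt) closes the pyran ring by classical intramolecular SNAr of the C2 alkoxide on the aryl fluoride and gives (2R,3R,4RS)-3,5,7-tris(benzyloxy)-2-[3,4-bis(benzyloxy)phenyl]-8-bromochroman-4-ol F1. F1 and 15 with TMSOTf in CH2Cl2 at −78 °C (Lewis-acid coupling of a 4-oxygenated flavan with a flavan-3-ol nucleophile) then give 17.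

Step 5. The aryllithium may lose LiF to an aryne, or the di-ortho-substituted nucleophile may add slowly, so that enolisation and epimerisation at the α-benzyloxy carbon compete. The fallback sets out from 7 and 3 and comes back at 10, bypassing 9 and step 6. TESCl and imidazole convert 7 into (2S,3R)-2-(benzyloxy)-3-[3,4-bis(benzyloxy)phenyl]-N-methoxy-N-methyl-3-(triethylsilyloxy)propanamide F2. DIBAL-H at −78 °C reduces it to (2S,3R)-2-(benzyloxy)-3-[3,4-bis(benzyloxy)phenyl]-3-(triethylsilyloxy)propanal F3. Bromine–magnesium exchange of 3 with i-PrMgCl·LiCl at −20 °C gives [4,6-bis(benzyloxy)-3-bromo-2-fluorophenyl]magnesium chloride F4, which does not lose fluoride readily. It adds to the aldehyde to give (1RS,2R,3R)-2-(benzyloxy)-3-[3,4-bis(benzyloxy)phenyl]-1-[4,6-bis(benzyloxy)-3-bromo-2-fluorophenyl]-3-(triethylsilyloxy)propan-1-ol F5. TBAF/AcOH removes the silyl group and gives 10.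

Step 11. The HBr released by hydrodebromination may poison the catalyst or cleave the acid-labile interflavan bond, and hydrogenolysis of the hindered secondary benzyl ether may stop short. The fallback sets out from 17 and comes back at 18. Bu3SnH and AIBN in toluene at 85 °C remove the bromine by radical reduction and give the benzylated dimer F6. Hydrogenolysis of this bromine-free compound (H2, Pd(OH)2/C, THF/MeOH) gives 18.

**Further compounds**
F1 | step 10 | (2R,3R,4RS)-3,5,7-tris(benzyloxy)-2-[3,4-bis(benzyloxy)phenyl]-8-bromochroman-4-ol | OC1c2c(OCc3ccccc3)cc(OCc3ccccc3)c(Br)c2O[C@H](c2ccc(OCc3ccccc3)c(OCc3ccccc3)c2)[C@@H]1OCc1ccccc1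
F2 | step 5 | (2S,3R)-2-(benzyloxy)-3-[3,4-bis(benzyloxy)phenyl]-N-methoxy-N-methyl-3-(triethylsilyloxy)propanamide | CC[Si](CC)(CC)O[C@H](c1ccc(OCc2ccccc2)c(OCc2ccccc2)c1)[C@H](OCc1ccccc1)C(=O)N(C)OC
F3 | step 5 | (2S,3R)-2-(benzyloxy)-3-[3,4-bis(benzyloxy)phenyl]-3-(triethylsilyloxy)propanal | CC[Si](CC)(CC)O[C@H](c1ccc(OCc2ccccc2)c(OCc2ccccc2)c1)[C@H](OCc1ccccc1)C=O
F4 | step 5 | [4,6-bis(benzyloxy)-3-bromo-2-fluorophenyl]magnesium chloride | Cl[Mg]c1c(F)c(Br)c(OCc2ccccc2)cc1OCc1ccccc1
F5 | step 5 | (1RS,2R,3R)-2-(benzyloxy)-3-[3,4-bis(benzyloxy)phenyl]-1-[4,6-bis(benzyloxy)-3-bromo-2-fluorophenyl]-3-(triethylsilyloxy)propan-1-ol | CC[Si](CC)(CC)O[C@H](c1ccc(OCc2ccccc2)c(OCc2ccccc2)c1)[C@H](OCc1ccccc1)C(O)c1c(F)c(Br)c(OCc2ccccc2)cc1OCc1ccccc1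
F6 | step 11 | benzylated dimer | O=C(O[C@H]1Cc2c(OCc3ccccc3)cc(OCc3ccccc3)c([C@H]3c4c(OCc5ccccc5)cc(OCc5ccccc5)cc4O[C@H](c4ccc(OCc5ccccc5)c(OCc5ccccc5)c4)[C@@H]3OCc3ccccc3)c2O[C@@H]1c1ccc(OCc2ccccc2)c(OCc2ccccc2)c1)c1ccc(OCc2ccccc2)cc1
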